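Assumption: germacrane numbering is used (ring C1–C10; C14 methyl on C10, C15 methyl on C4; C7 carries C11 with C12 and C13), so the target is (4R,5S,6R,7R,10S)-4,5,11-trihydroxygermacran-6-yl (2Z)-2-methylbut-2-enoate (angelate); (R)-citronellyl bromide is taken as commercial.

**Retrosynthetic overview**
1. Target ⇒ Markovnikov hydration of C11=C12 and anti opening (water at C4, inversion) of the 4,5-epoxide of 4,5-epoxygermacr-11-en-6-yl angelate; the angelate goes on the single C6 hydroxyl.
2. Ten-membered ring ⇒ C6–C7 bond by cationic closure of the distal prenyl alkene onto the C6 aldehyde of (2R,3S)-2,3-epoxy-6,7-dihydrofarnesal. This is the farnesyl C1-to-C10 closure of germacrane biosynthesis, with the C11 cation ending by proton loss.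
3. Epoxy aldehyde ⇒ Sharpless epoxidation and oxidation of (2E,7S)-6,7-dihydrofarnesol ⇒ methylalumination/hydroxymethylation of a C13 alkyne ⇒ (R)-citronellyl bromide + propyne.
4. Ring order: oxirane first (step 3), then the ten-membered carbocycle (step 5); the oxirane is opened in step 7.

**Route**

Step 1
Reactants: 1 (R)-citronellyl bromide; 2 propyne
Product: 5 (6S)-6,10-dimethylundec-9-en-1-yne, via 1,3-dilithiopropyne 3 (not isolated), via lithium acetylide 4 (not isolated)
Conditions: 2, n-BuLi (2 equiv per 2), TMEDA, THF/hexane, −78 to 0 °C; then 1, −78 °C to rt; then H2O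
Reagents that add atoms: none
Why: Propargyl dianion alkylation: the sp3 carbanion of 1,3-dilithiopropyne is far more nucleophilic than its acetylide end, so SN2 attack on the primary bromide gives the three-carbon-extended acetylide and then the terminal alkyne, while the methyl stereocentre of 1 (the future C10, S in the target) is untouched.

Step 2
Reactants: 5 (6S)-6,10-dimethylundec-9-en-1-yne
Product: 8 (2E,7S)-3,7,11-trimethyldodeca-2,10-dien-1-ol, via alkenylalane 6 (not isolated), via lithium alanate 7 (not isolated)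
Conditions: Me3Al, Cp2ZrCl2 (0.2 equiv), CH2Cl2, 0 °C to rt; then n-BuLi, THF, −78 °C; (CH2O)n, rt; then H2O
Reagents that add atoms: trimethylaluminium, C[Al](C)C; formaldehyde (from paraformaldehyde), C=O
Why: Negishi zirconium-catalysed carboalumination adds methyl and aluminium syn across the terminal alkyne with methyl on the internal carbon, and hydroxymethylation of the alanate proceeds with retention, fixing the 2E geometry that later becomes the anti 4,5-diol; the trisubstituted alkene is inert.

Step 3
Reactants: 8 (2E,7S)-3,7,11-trimethyldodeca-2,10-dien-1-ol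
Product: 9 [(2S,3S)-3-[(4S)-4,8-dimethylnon-7-en-1-yl]-3-methyloxiran-2-yl]methanol
Conditions: Ti(OiPr)4 (0.1 equiv), L-(+)-diethyl tartrate (0.12 equiv), t-BuOOH, 4 Å MS, CH2Cl2, −20 °C
Reagents that add atoms: tert-butyl hydroperoxide, CC(C)(C)OO
Why: Sharpless asymmetric epoxidation: as with geraniol, L-(+)-diethyl tartrate gives the (2S,3S)-epoxide of the E allylic alcohol under reagent control, setting the future C5 (S, kept) and C4 (S, inverted in step 7); the remote alkene and the C7 centre play no part.

Step 4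
Reactants: 9 [(2S,3S)-3-[(4S)-4,8-dimethylnon-7-en-1-yl]-3-methyloxiran-2-yl]methanol
Product: 10 (2R,3S)-3-[(4S)-4,8-dimethylnon-7-en-1-yl]-3-methyloxirane-2-carbaldehyde
Conditions: TEMPO (0.1 equiv), PhI(OAc)2, CH2Cl2, rt
Reagents that add atoms: none
Why: Oxoammonium (TEMPO) oxidation of the primary alcohol stops at the aldehyde under near-neutral conditions that do not epimerise the α-carbon or touch the epoxide and the alkene (the 2S to 2R change is only a priority change).

Step 5
Reactants: 10 (2R,3S)-3-[(4S)-4,8-dimethylnon-7-en-1-yl]-3-methyloxirane-2-carbaldehyde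
Product: 12 (4S,5S,6R,7S,10S)-4,5-epoxygermacr-11-en-6-ol, via C11 cation zwitterion 11 (not isolated)
Conditions: Me2AlCl (2.5 equiv), CH2Cl2, −78 to −40 °C, 10 added over 12 h to 1 mM; then H2O
Reagents that add atoms: none
Why: Proposed new method: a Prins-type (carbonyl-ene) macrocyclisation in which the aldehyde carbon, activated as a five-membered Me2Al chelate with the epoxide oxygen, plays the role of farnesyl C1 and is attacked by the distal trisubstituted alkene to give tertiary C11 cation 11, which ends by loss of a methyl proton (taken up by an aluminium-bound methyl as methane) to leave the isopropenyl group; the closest known reactions are the Lewis acid carbonyl-ene cyclisation of citronellal to isopulegol, aluminium-promoted ene macrocyclisations of alkynals to 12- to 14-membered rings, and Me2AlCl chelation-controlled carbonyl additions; ring closure is helped by the absence of the central farnesyl alkene (no six-membered alternative) and by high dilution, chelation directs attack to the carbonyl face anti to C4 so that O5 and O6 become syn (6R), and an open transition state with C5/C8 and O6/C11 both antiperiplanar about the forming bond sets C7 (S in 12, R once C11 is hydroxylated).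

Step 6
Reactants: 12 (4S,5S,6R,7S,10S)-4,5-epoxygermacr-11-en-6-ol; 13 angelic acid
Product: 15 (4S,5S,6R,7S,10S)-4,5-epoxygermacr-11-en-6-yl angelate, via mixed anhydride 14 (not isolated)
Conditions: 13, 2,4,6-Cl3C6H2COCl, Et3N (excess), PhMe, rt; then 12, 80 °C
Reagents that add atoms: none
Why: Yamaguchi-type mixed-anhydride acylation run without DMAP transfers the angeloyl group to the only hydroxyl (C6, retention) under conditions known to avoid Z-to-E isomerisation to the tiglate, and the weakly basic medium leaves the epoxide alone.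

Step 7
Reactants: 15 (4S,5S,6R,7S,10S)-4,5-epoxygermacr-11-en-6-yl angelate
Product: 16 (4R,5S,6R,7S,10S)-4,5-dihydroxygermacr-11-en-6-yl angelate
Conditions: HClO4 (0.05 equiv), THF/H2O 3:1, 0 °C
Reagents that add atoms: water, O
Why: Acid-catalysed (borderline A-2) epoxide hydrolysis: water attacks the tertiary C4 with inversion while the C5–O bond, deactivated by the neighbouring acyloxy carbon, stays intact, turning the (4S,5S)-epoxide into the (4R,5S) anti-diol; dilute acid at 0 °C spares the isopropenyl group and the ester, and no C11 hydroxyl is yet present to compete as an internal nucleophile.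

Step 8
Reactants: 16 (4R,5S,6R,7S,10S)-4,5-dihydroxygermacr-11-en-6-yl angelate
Product: 18 (4R,5S,6R,7R,10S)-4,5,11-trihydroxygermacran-6-yl angelate, via C11 hydroperoxide 17 (not isolated)
Conditions: Co(acac)2 (0.2 equiv), PhSiH3, O2 (1 atm), THF, rt; then PPh3
Reagents that add atoms: dioxygen, O=O
Why: Mukaiyama hydration (cobalt hydride hydrogen-atom transfer, O2 trapping, reduction of hydroperoxide 17) is Markovnikov-selective for the electron-rich 1,1-disubstituted alkene, whereas the electron-poor trisubstituted angelate is a poor substrate for Co(acac)2, and the neutral conditions avoid acyl migration; C11 is not stereogenic and C7 is untouched (S to R is only a priority change).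

**Compound list**
1 | (R)-citronellyl bromide, (6R)-8-bromo-2,6-dimethyloct-2-ene | CC(C)=CCC[C@@H](C)CCBr | starting material
2 | propyne | CC#C | starting material
3 | 1,3-dilithiopropyne | [Li]CC#C[Li] | intermediate (not isolated)
4 | lithium (6S)-6,10-dimethylundec-9-en-1-yn-1-ide | CC(C)=CCC[C@@H](C)CCCC#C[Li] | intermediate (not isolated)
5 | (6S)-6,10-dimethylundec-9-en-1-yne | CC(C)=CCC[C@@H](C)CCCC#C | intermediate
6 | dimethyl[(1E,6S)-2,6,10-trimethylundeca-1,9-dien-1-yl]alane | CC(C)=CCC[C@@H](C)CCC/C(C)=C/[Al](C)C | intermediate (not isolated)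
7 | lithium butyl(dimethyl)[(1E,6S)-2,6,10-trimethylundeca-1,9-dien-1-yl]alanate | CC(C)=CCC[C@@H](C)CCC/C(C)=C/[Al-](C)(C)CCCC.[Li+] | intermediate (not isolated)
8 | (2E,7S)-3,7,11-trimethyldodeca-2,10-dien-1-ol, (7S)-6,7-dihydrofarnesol | CC(C)=CCC[C@@H](C)CCC/C(C)=C/CO | intermediate
9 | [(2S,3S)-3-[(4S)-4,8-dimethylnon-7-en-1-yl]-3-methyloxiran-2-yl]methanol | OC[C@@H]1O[C@@]1(C)CCC[C@H](C)CCC=C(C)C | intermediate
10 | (2R,3S)-3-[(4S)-4,8-dimethylnon-7-en-1-yl]-3-methyloxirane-2-carbaldehyde | O=C[C@@H]1O[C@@]1(C)CCC[C@H](C)CCC=C(C)C | intermediate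
11 | C11 carbocation/aluminate zwitterion of the closed ring (Me2ClAl–O on C6, cation at C11) | C[Al-](C)(Cl)O[C@@H]1[C@H]([C+](C)C)CC[C@@H](C)CCC[C@]2(C)O[C@@H]12 | intermediate (not isolated)
12 | (4S,5S,6R,7S,10S)-4,5-epoxygermacr-11-en-6-ol; ten-membered ring with trans-4,5-epoxide, 6-OH, 7-isopropenyl, 4- and 10-methyl | O[C@@H]1[C@H](C(C)=C)CC[C@@H](C)CCC[C@]2(C)O[C@@H]12 | intermediate
13 | angelic acid, (2Z)-2-methylbut-2-enoic acid | C/C=C(/C)C(=O)O | starting material
14 | angelic 2,4,6-trichlorobenzoic anhydride | C/C=C(/C)C(=O)OC(=O)c1c(Cl)cc(Cl)cc1Cl | intermediate (not isolated)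
15 | (4S,5S,6R,7S,10S)-4,5-epoxygermacr-11-en-6-yl angelate | C/C=C(/C)C(=O)O[C@@H]1[C@H](C(C)=C)CC[C@@H](C)CCC[C@]2(C)O[C@@H]12 | intermediate
16 | (4R,5S,6R,7S,10S)-4,5-dihydroxygermacr-11-en-6-yl angelate | C/C=C(/C)C(=O)O[C@@H]1[C@H](C(C)=C)CC[C@@H](C)CCC[C@@](C)(O)[C@H]1O | intermediate
17 | (4R,5S,6R,7R,10S)-11-hydroperoxy-4,5-dihydroxygermacran-6-yl angelate | C/C=C(/C)C(=O)O[C@@H]1[C@H](C(C)(C)OO)CC[C@@H](C)CCC[C@@](C)(O)[C@H]1O | intermediate (not isolated)
18 | (4R,5S,6R,7R,10S)-4,5,11-trihydroxygermacran-6-yl angelate, CNP0130723.1 | C/C=C(/C)C(=O)O[C@@H]1[C@H](C(C)(C)O)CC[C@@H](C)CCC[C@@](C)(O)[C@H]1O | target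

**Totals**
Total step count: 8. Longest linear sequence: 8 steps (1 to 18).

**Steps most likely to fail**

Step 5 (ring closure). Risks are oligomerisation despite dilution, methyl transfer or epoxide opening by the aluminium reagent, and the wrong C6 or C7 configuration; the stereochemical outcome is a model-based prediction, not a precedented result. Fallback: replace the electrophile-driven closure by a nucleophile-driven Barbier-type closure of the same C6–C7 bond. Setting out from 9, ene-type chlorination of the prenyl terminus (Ca(OCl)2, solid CO2, CH2Cl2/H2O) gives the rearranged allylic chloride [(2S,3S)-3-[(4S)-7-chloro-4,8-dimethylnon-8-en-1-yl]-3-methyloxiran-2-yl]methanol F1 as both C–Cl epimers. TEMPO/PhI(OAc)2 then gives (2R,3S)-3-[(4S)-7-chloro-4,8-dimethylnon-8-en-1-yl]-3-methyloxirane-2-carbaldehyde F2. Pd(PPh3)4 (cat.) with Et2Zn in THF at high dilution converts the allylic chloride into an allylzinc that adds to the aldehyde through its more substituted terminus, coming back to the route at 12.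

Step 6 (angeloylation). Risks are low conversion at the hindered C6 hydroxyl and Z-to-E isomerisation to the tiglate. Fallback: build the Z double bond on the ester instead of transferring it. Setting out from 12, DCC/DMAP esterification with 2-[bis(2,2,2-trifluoroethoxy)phosphoryl]propanoic acid gives the phosphonate ester (4S,5S,6R,7S,10S)-4,5-epoxygermacr-11-en-6-yl 2-[bis(2,2,2-trifluoroethoxy)phosphoryl]propanoate F3. Still–Gennari olefination (KN(SiMe3)2, 18-crown-6, THF, −78 °C, acetaldehyde) gives the Z-trisubstituted enoate and comes back to the route at 15.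

Step 7 (epoxide hydrolysis in the ten-membered ring). Risks are transannular hydride shift or isopropenyl participation at the developing C4 cation, and participation or migration of the C6 acyl group. Fallback: open the oxirane in the acyclic series, before the ring exists, and carry the diol as an acetonide. Setting out from 9, Ac2O/pyridine gives the epoxy acetate [(2S,3S)-3-[(4S)-4,8-dimethylnon-7-en-1-yl]-3-methyloxiran-2-yl]methyl acetate F4. BF3·OEt2 (cat.) in acetone at −20 °C opens the oxirane at the tertiary carbon with inversion and closes the dioxolane, giving [(4S,5R)-5-[(4S)-4,8-dimethylnon-7-en-1-yl]-2,2,5-trimethyl-1,3-dioxolan-4-yl]methyl acetate F5. K2CO3/MeOH gives the alcohol [(4S,5R)-5-[(4S)-4,8-dimethylnon-7-en-1-yl]-2,2,5-trimethyl-1,3-dioxolan-4-yl]methanol F6, and TEMPO/PhI(OAc)2 gives the aldehyde (4R,5R)-5-[(4S)-4,8-dimethylnon-7-en-1-yl]-2,2,5-trimethyl-1,3-dioxolane-4-carbaldehyde F7. The Me2AlCl closure of step 5, now a chelation-controlled addition to an α-alkoxy aldehyde, gives (4R,5S,6R,7S,10S)-4,5-(isopropylidenedioxy)germacr-11-en-6-ol F8. Angeloylation as in step 6 gives (4R,5S,6R,7S,10S)-4,5-(isopropylidenedioxy)germacr-11-en-6-yl angelate F9, and 60% aqueous AcOH at 40 °C removes the acetonide, coming back to the route at 16.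

Further compounds
F1 | step 5 | [(2S,3S)-3-[(4S)-7-chloro-4,8-dimethylnon-8-en-1-yl]-3-methyloxiran-2-yl]methanol (both C–Cl epimers) | OC[C@@H]1O[C@@]1(C)CCC[C@H](C)CCC(Cl)C(C)=C
F2 | step 5 | (2R,3S)-3-[(4S)-7-chloro-4,8-dimethylnon-8-en-1-yl]-3-methyloxirane-2-carbaldehyde (both C–Cl epimers) | O=C[C@@H]1O[C@@]1(C)CCC[C@H](C)CCC(Cl)C(C)=C
F3 | step 6 | (4S,5S,6R,7S,10S)-4,5-epoxygermacr-11-en-6-yl 2-[bis(2,2,2-trifluoroethoxy)phosphoryl]propanoate (both α-epimers) | CC(P(=O)(OCC(F)(F)F)OCC(F)(F)F)C(=O)O[C@@H]1[C@H](C(C)=C)CC[C@@H](C)CCC[C@]2(C)O[C@@H]12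
F4 | step 7 | [(2S,3S)-3-[(4S)-4,8-dimethylnon-7-en-1-yl]-3-methyloxiran-2-yl]methyl acetate | CC(=O)OC[C@@H]1O[C@@]1(C)CCC[C@H](C)CCC=C(C)C
F5 | step 7 | [(4S,5R)-5-[(4S)-4,8-dimethylnon-7-en-1-yl]-2,2,5-trimethyl-1,3-dioxolan-4-yl]methyl acetate | CC(=O)OC[C@@H]1OC(C)(C)O[C@]1(C)CCC[C@H](C)CCC=C(C)C
F6 | step 7 | [(4S,5R)-5-[(4S)-4,8-dimethylnon-7-en-1-yl]-2,2,5-trimethyl-1,3-dioxolan-4-yl]methanol | OC[C@@H]1OC(C)(C)O[C@]1(C)CCC[C@H](C)CCC=C(C)C
F7 | step 7 | (4R,5R)-5-[(4S)-4,8-dimethylnon-7-en-1-yl]-2,2,5-trimethyl-1,3-dioxolane-4-carbaldehyde | O=C[C@@H]1OC(C)(C)O[C@]1(C)CCC[C@H](C)CCC=C(C)C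
F8 | step 7 | (4R,5S,6R,7S,10S)-4,5-(isopropylidenedioxy)germacr-11-en-6-ol | O[C@@H]1[C@H](C(C)=C)CC[C@@H](C)CCC[C@@]2(C)OC(C)(C)O[C@@H]12
F9 | step 7 | (4R,5S,6R,7S,10S)-4,5-(isopropylidenedioxy)germacr-11-en-6-yl angelate | C/C=C(/C)C(=O)O[C@@H]1[C@H](C(C)=C)CC[C@@H](C)CCC[C@@]2(C)OC(C)(C)O[C@@H]12
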